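**Retrosynthetic overview**

1. Target 16 ⇐ 15 ⇐ 14 by protecting-group cleavage only (BBr3, then TFA going backwards); all skeletal bonds and both stereocentres are already present in 14.
2. 14 ⇒ racemic α-keto tetraester 12, disconnecting the lactone bond O2–C1 and the C3–H bond. The strategy rests on C4 of the isochroman-1-one: it is benzylic (C4a), α to C3 and γ to the tert-butyl ester through Cα=Cβ, so with C3 as a ketone it epimerises freely. One catalyst-controlled hydride transfer to C3 therefore fixes C3 and C4, and the C3 hydroxyl then closes the lactone ring, the only ring formed in the route.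
3. 12 ⇒ arylpyruvate 7 + (Z)-enol triflate 11 (C4–Cα bond by addition–elimination).
4. 7 ⇐ toluate 4 + dimethyl oxalate 5 (C3–C4 bond, lateral lithiation) ⇐ acid 1 (ortho-methylation, esterification); 11 ⇐ tert-butyl acetate 8 + 5 (Claisen condensation, enol triflation).

Key step: step 7

Numbering: C1–C8a are the positions of the isochroman-1-one of the target; Cα and Cβ are the side-chain alkene carbons bearing CO2Me and H.

Assumption: in the hydride transfer, the ester carbonyl of an α-keto ester takes the place of the aryl group of an aryl ketone. The catalyst enantiomer is chosen to deliver hydride to the Re face of C3 (3S).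

Remark: 12 is drawn as the keto tautomer and is used as the tautomer mixture. It should be kept cold and carried on promptly, because its enol can close onto the ortho ester.

**Route**

Step 1
Reactants: 1 2,4,5-trimethoxybenzoic acid
Product: 3 3,4,6-trimethoxy-2-methylbenzoic acid, via lithium 6-lithio-2,4,5-trimethoxybenzoate 2 (not isolated)
Conditions: s-BuLi (2.2 equiv), TMEDA, THF, −78 °C; MeI, −78 °C → rt; aq. HCl
Reagents that add atoms: iodomethane, CI
Why: Directed ortho-metalation of the lithium carboxylate, in which the only C–H ortho to the carboxylate is also ortho to the 5-methoxy group so both directing groups converge on it, followed by SN2 methylation of the aryllithium.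

Step 2
Reactants: 3 3,4,6-trimethoxy-2-methylbenzoic acid
Product: 4 methyl 3,4,6-trimethoxy-2-methylbenzoate
Conditions: MeI, K2CO3, DMF, rt
Reagents that add atoms: iodomethane, CI
Why: O-alkylation of the carboxylate (SN2 on iodomethane) avoids the crowded tetrahedral intermediate that makes Fischer esterification of a 2,6-disubstituted benzoic acid slow.

Step 3
Reactants: 4 methyl 3,4,6-trimethoxy-2-methylbenzoate; 5 dimethyl oxalate
Product: 7 methyl 3,4,6-trimethoxy-2-(3-methoxy-2,3-dioxopropyl)benzoate, via methyl 2-(lithiomethyl)-3,4,6-trimethoxybenzoate 6 (not isolated)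
Conditions: LDA (2.2 equiv), THF, −78 °C; (CO2Me)2, −78 °C; AcOH, −78 °C, cold work-up
Reagents that add atoms: none
Why: Lateral lithiation of the ortho-toluate followed by crossed Claisen acylation with the non-enolisable oxalate, the second equivalent of base holding the arylpyruvate as its enolate until the cold acidic quench so that the enol does not close onto the ortho ester.

Step 4
Reactants: 8 tert-butyl acetate; 5 dimethyl oxalate
Product: 10 4-tert-butyl 1-methyl 2-oxobutanedioate, via tert-butyl acetate lithium enolate 9 (not isolated)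
Conditions: LDA, THF, −78 °C (2 equiv of enolate); (CO2Me)2 (1 equiv), −78 → 0 °C; 1 M HCl
Reagents that add atoms: none
Why: Crossed Claisen condensation of the ester enolate with the non-enolisable oxalate, driven by deprotonation of the oxaloacetate by the second equivalent of enolate.

Step 5
Reactants: 10 4-tert-butyl 1-methyl 2-oxobutanedioate
Product: 11 4-tert-butyl 1-methyl (2Z)-2-{[(trifluoromethyl)sulfonyl]oxy}but-2-enedioate
Conditions: Tf2O, sat. aq. LiOH, toluene, 0–5 °C
Reagents that add atoms: trifluoromethanesulfonic anhydride, O=S(=O)(OS(=O)(=O)C(F)(F)F)C(F)(F)F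
Why: O-sulfonylation of the lithium-chelated enolate, in which lithium bridges the enolate oxygen and the tert-butyl ester carbonyl and so holds them cis, which should give the (Z)-enol triflate (any (E)-isomer to be removed by chromatography).

Step 6
Reactants: 7 methyl 3,4,6-trimethoxy-2-(3-methoxy-2,3-dioxopropyl)benzoate; 11 4-tert-butyl 1-methyl (2Z)-2-{[(trifluoromethyl)sulfonyl]oxy}but-2-enedioate
Product: 12 4-tert-butyl 1-methyl (2E)-2-{3-methoxy-2,3-dioxo-1-[2,3,5-trimethoxy-6-(methoxycarbonyl)phenyl]propyl}but-2-enedioate (racemic at C4)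
Conditions: Cs2CO3 (2.2 equiv), MeCN, 0 °C → rt; cold aq. citric acid
Reagents that add atoms: none
Why: Conjugate addition–elimination (nucleophilic vinylic substitution) in which the caesium enolate of 7 adds through its benzylic carbon to the triflate-bearing carbon of 11 (β to the tert-butyl ester, a vinylogous acyl triflate) and the resulting ester enolate expels triflate with retention, placing C4 cis to CO2tBu; C4 is formed racemic and labile, as step 7 requires.

Step 7
Reactants: 12 4-tert-butyl 1-methyl (2E)-2-{3-methoxy-2,3-dioxo-1-[2,3,5-trimethoxy-6-(methoxycarbonyl)phenyl]propyl}but-2-enedioate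
Product: 14 methyl (3S,4R)-4-[(2E)-4-tert-butoxy-1-methoxy-1,4-dioxobut-2-en-2-yl]-5,6,8-trimethoxy-1-oxo-3,4-dihydro-1H-isochromene-3-carboxylate, via open-chain (3S,4R)-hydroxy tetraester 13 (not isolated)
Conditions: RuCl(TsDPEN)(p-cymene) (3 mol%, whichever enantiomer leads to the 3S lactone), HCO2H/Et3N (5:2), DMF, 30 °C
Reagents that add atoms: none
Why: Dynamic kinetic resolution by Noyori–Ikariya asymmetric transfer hydrogenation: in the formate/amine medium 12 enolises towards C4, so its C4 epimers interconvert faster than the Ru–H/N–H species, regenerated by formic acid, transfers hydride and proton to the C3 carbonyl through the outer-sphere six-membered transition state. The closest known reaction is the Ru(II)–arene/N-sulfonyl-1,2-diamine transfer hydrogenation of racemic β-aryl α-keto esters with lactonisation in the same flask. The C3 hydroxyl of 13 then attacks the ortho methyl ester in a 6-exo-trig acyl substitution that forms O2–C1, expels methanol and closes the lactone ring of the isochroman-1-one. C3 is set by the catalyst, which delivers hydride to the Re face (3S); C4 is set by selection of the (4R)-epimer, the one that can hold its 2,6-disubstituted aryl group anti to the incoming hydride on that face (Felkin–Anh), which corresponds to the 3,4-trans lactone. The step needs 1,2-reduction of the ketone in preference to the fumarate C=C, which the polar outer-sphere mechanism and the far more electrophilic α-keto ester should secure. It also needs closure on the benzoate and not on a side-chain ester: the tert-butyl ester is too hindered, and the Cα methyl ester is conjugated and reachable only by turning C3 into the alkene plane, which drives the aryl group against the cis tert-butyl ester (A1,3 strain), whereas the benzoate is held perpendicular to the ring by its two ortho substituents with its π* directed at the C3 hydroxyl.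

Step 8
Reactants: 14 methyl (3S,4R)-4-[(2E)-4-tert-butoxy-1-methoxy-1,4-dioxobut-2-en-2-yl]-5,6,8-trimethoxy-1-oxo-3,4-dihydro-1H-isochromene-3-carboxylate
Product: 15 (2E)-4-methoxy-4-oxo-3-[(3S,4R)-5,6,8-trimethoxy-3-(methoxycarbonyl)-1-oxo-3,4-dihydro-1H-isochromen-4-yl]but-2-enoic acid
Conditions: TFA/CH2Cl2 (1:3), 0 °C → rt
Reagents that add atoms: none
Why: Acid-catalysed alkyl–oxygen cleavage of the tert-butyl ester with loss of 2-methylpropene, under which methyl esters, lactone and aryl ethers are inert and, no base being present, C3, C4 and the alkene geometry are not touched.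

Step 9
Reactants: 15 (2E)-4-methoxy-4-oxo-3-[(3S,4R)-5,6,8-trimethoxy-3-(methoxycarbonyl)-1-oxo-3,4-dihydro-1H-isochromen-4-yl]but-2-enoic acid
Product: 16 (2E)-4-methoxy-4-oxo-3-[(3S,4R)-5,6,8-trihydroxy-3-(methoxycarbonyl)-1-oxo-3,4-dihydro-1H-isochromen-4-yl]but-2-enoic acid (target)
Conditions: BBr3 (8 equiv), CH2Cl2, −78 → 0 °C; ice-water; under Ar
Reagents that add atoms: none
Why: Lewis-acid ether cleavage (bromide attacks the O-methyl group of each ArO(Me)–BBr3 adduct), the 8-methoxy group assisted by chelation to the lactone carbonyl and the 5,6-pair leaving as a cyclic borate, while aliphatic methyl esters and the lactone should react much more slowly at or below 0 °C and the acidic medium leaves both stereocentres alone.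

**Compound list**

1 | 2,4,5-trimethoxybenzoic acid | COc1cc(OC)c(C(=O)O)cc1OC | starting material
2 | lithium 6-lithio-2,4,5-trimethoxybenzoate | [Li]c1c(OC)c(OC)cc(OC)c1C(=O)O[Li] | intermediate
3 | 3,4,6-trimethoxy-2-methylbenzoic acid | Cc1c(OC)c(OC)cc(OC)c1C(=O)O | intermediate
4 | methyl 3,4,6-trimethoxy-2-methylbenzoate | Cc1c(OC)c(OC)cc(OC)c1C(=O)OC | intermediate
5 | dimethyl oxalate | COC(=O)C(=O)OC | starting material
6 | methyl 2-(lithiomethyl)-3,4,6-trimethoxybenzoate | [Li]Cc1c(OC)c(OC)cc(OC)c1C(=O)OC | intermediate
7 | methyl 3,4,6-trimethoxy-2-(3-methoxy-2,3-dioxopropyl)benzoate | COC(=O)C(=O)Cc1c(OC)c(OC)cc(OC)c1C(=O)OC | intermediate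
8 | tert-butyl acetate | CC(=O)OC(C)(C)C | starting material
9 | tert-butyl acetate lithium enolate | [Li]OC(=C)OC(C)(C)C | intermediate
10 | 4-tert-butyl 1-methyl 2-oxobutanedioate | COC(=O)C(=O)CC(=O)OC(C)(C)C | intermediate
11 | 4-tert-butyl 1-methyl (2Z)-2-{[(trifluoromethyl)sulfonyl]oxy}but-2-enedioate | COC(=O)/C(OS(=O)(=O)C(F)(F)F)=C/C(=O)OC(C)(C)C | intermediate
12 | 4-tert-butyl 1-methyl (2E)-2-{3-methoxy-2,3-dioxo-1-[2,3,5-trimethoxy-6-(methoxycarbonyl)phenyl]propyl}but-2-enedioate, racemic at C4 | COC(=O)/C(=C/C(=O)OC(C)(C)C)C(C(=O)C(=O)OC)c1c(OC)c(OC)cc(OC)c1C(=O)OC | intermediate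
13 | 4-tert-butyl 1-methyl (2E)-2-{(1R,2S)-2-hydroxy-3-methoxy-3-oxo-1-[2,3,5-trimethoxy-6-(methoxycarbonyl)phenyl]propyl}but-2-enedioate | COC(=O)/C(=C/C(=O)OC(C)(C)C)[C@@H](c1c(OC)c(OC)cc(OC)c1C(=O)OC)[C@H](O)C(=O)OC | intermediate
14 | methyl (3S,4R)-4-[(2E)-4-tert-butoxy-1-methoxy-1,4-dioxobut-2-en-2-yl]-5,6,8-trimethoxy-1-oxo-3,4-dihydro-1H-isochromene-3-carboxylate | COC(=O)/C(=C/C(=O)OC(C)(C)C)[C@H]1c2c(OC)c(OC)cc(OC)c2C(=O)O[C@@H]1C(=O)OC | intermediate
15 | (2E)-4-methoxy-4-oxo-3-[(3S,4R)-5,6,8-trimethoxy-3-(methoxycarbonyl)-1-oxo-3,4-dihydro-1H-isochromen-4-yl]but-2-enoic acid | COC(=O)/C(=C/C(=O)O)[C@H]1c2c(OC)c(OC)cc(OC)c2C(=O)O[C@@H]1C(=O)OC | intermediate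
16 | (2E)-4-methoxy-4-oxo-3-[(3S,4R)-5,6,8-trihydroxy-3-(methoxycarbonyl)-1-oxo-3,4-dihydro-1H-isochromen-4-yl]but-2-enoic acid | COC(=O)/C(=C/C(=O)O)[C@H]1c2c(O)c(O)cc(O)c2C(=O)O[C@@H]1C(=O)OC | target

**Step count**

Total: 9 steps. Longest linear sequence: 7 steps (steps 1, 2, 3, 6, 7, 8, 9 from 1); the triflate branch (steps 4, 5) joins at step 6.

**Steps most likely to fail**

1. Step 7. The catalyst may not discriminate the two C4 epimers well enough in the hydride transfer, giving cis/trans lactone mixtures. The amine may also move the Cα=Cβ double bond towards C4 before reduction, or the C3 hydroxyl (or the enol before reduction) may close on the wrong ester. The fallback sets out from 12 and gives up the dynamic resolution. Reduction with NaBH4/CeCl3 in MeOH–THF at −78 °C under Felkin–Anh control (hydride anti to the aryl group) should give the (3S*,4R*) hydroxy ester as the racemate, that is 13 together with its enantiomer, the (1S,2R)-hydroxy tetraester F1. Closure with catalytic camphorsulfonic acid in toluene should give the racemic trans-lactone, that is 14 together with its enantiomer, the (3R,4S)-lactone F2. Preparative chromatography on a chiral stationary phase then delivers 14, where the route is rejoined.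

2. Step 6. The hindered enolate may attack through oxygen, or at the unsubstituted alkene carbon of 11 with later loss of triflate (cine-substitution, which would exchange the positions of the two side-chain esters). The base may also eliminate the triflate to the acetylenic diester, with the same loss of regiochemical information. The fallback sets out from 7 and makes the bond by cross-coupling, in which carbon–carbon bond formation can occur only at the carbon that carried the triflate. Silylation (TBSOTf, Et3N, CH2Cl2, 0 °C) gives the (Z)-tert-butyldimethylsilyl enol ether F3. Palladium-catalysed α-alkenylation via the tin enolate (Pd2(dba)3, P(t-Bu)3, Bu3SnF, toluene, 60 °C) with triflate 11 (oxidative addition, transmetalation, reductive elimination with retention of alkene geometry) returns 12.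

3. Step 9. Cleavage of the three ethers may be incomplete, aliphatic methyl esters or the lactone C3–O bond may be cleaved in competition, and the 1,2,4-triol may oxidise in air during work-up. The fallback sets out from 15 and replaces global Lewis-acid dealkylation by oxidative demethylation. Ceric ammonium nitrate (MeCN/H2O, 0 °C) oxidises the para-related C5/C8 dimethoxy pair to the methoxy-p-quinone F4. Sodium dithionite reduces it to the 5,8-dihydroxy-6-methoxy lactone F5. BCl3 (CH2Cl2, −78 → 0 °C) then removes the one remaining methyl ether, which is flanked by a free hydroxyl, and gives 16.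

Further compounds
F1 | step 7 | 4-tert-butyl 1-methyl (2E)-2-{(1S,2R)-2-hydroxy-3-methoxy-3-oxo-1-[2,3,5-trimethoxy-6-(methoxycarbonyl)phenyl]propyl}but-2-enedioate | COC(=O)/C(=C/C(=O)OC(C)(C)C)[C@H](c1c(OC)c(OC)cc(OC)c1C(=O)OC)[C@@H](O)C(=O)OC
F2 | step 7 | methyl (3R,4S)-4-[(2E)-4-tert-butoxy-1-methoxy-1,4-dioxobut-2-en-2-yl]-5,6,8-trimethoxy-1-oxo-3,4-dihydro-1H-isochromene-3-carboxylate | COC(=O)/C(=C/C(=O)OC(C)(C)C)[C@@H]1c2c(OC)c(OC)cc(OC)c2C(=O)O[C@H]1C(=O)OC
F3 | step 6 | methyl 2-[(1Z)-2-{[tert-butyl(dimethyl)silyl]oxy}-3-methoxy-3-oxoprop-1-en-1-yl]-3,4,6-trimethoxybenzoate | COC(=O)/C(O[Si](C)(C)C(C)(C)C)=C/c1c(OC)c(OC)cc(OC)c1C(=O)OC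
F4 | step 9 | (2E)-4-methoxy-3-[(3S,4R)-6-methoxy-3-(methoxycarbonyl)-1,5,8-trioxo-3,4,5,8-tetrahydro-1H-isochromen-4-yl]-4-oxobut-2-enoic acid | COC(=O)/C(=C/C(=O)O)[C@H]1C2=C(C(=O)O[C@@H]1C(=O)OC)C(=O)C=C(OC)C2=O
F5 | step 9 | (2E)-3-[(3S,4R)-5,8-dihydroxy-6-methoxy-3-(methoxycarbonyl)-1-oxo-3,4-dihydro-1H-isochromen-4-yl]-4-methoxy-4-oxobut-2-enoic acid | COC(=O)/C(=C/C(=O)O)[C@H]1c2c(O)c(OC)cc(O)c2C(=O)O[C@@H]1C(=O)OC
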